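The second nucleophile pulls on the intermediate harder than the first nucleophile at full charge, 1120 s⁻¹ against 102 s⁻¹, so the order of addition should matter.

| flask | substrate | first nucleophile | second nucleophile | time | remark |
|---|---|---|---|---|---|
| midnight | 0.070 M | 0.350 M | 0.140 M (fed, over 15 s) | 40 s | all else is in the flask from the start; the feed brings no volume worth counting |
| summer | 0.070 M (fed, over 15 s) | 0.350 M | 0.140 M | 40 s | all else is in the flask from the start; the feed brings no volume worth counting |
| noon | 0.070 M (fed, over 4.0 s) | 0.350 M | 0.140 M | 40 s | all else is in the flask from the start; the feed brings no volume worth counting |
| spring | 0.070 M (in portions, 4, over 15 s) | 0.350 M | 0.140 M | 40 s | first portion at the start, last at 15 s |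
| dusk | 0.070 M | 0.350 M | 0.140 M | 40 s | everything together at the start |

    substrate → intermediate (k1 = 1.2 s⁻¹)
    intermediate → solvolysis product (k2 = 62 s⁻¹)
    first nucleophile + intermediate → target (k3 = 290 L mol⁻¹ s⁻¹)
    second nucleophile + intermediate → other capture product (k4 = 8000 L mol⁻¹ s⁻¹)
    second nucleophile → decomposed reagent (k5 = 0.13 s⁻¹)

- the flask that comes out highest in amount of target, in percent of the substrate charged, or "all alike" when all lie within 1.5 percentage points (midnight / summer / noon / spring / dusk / all alike)
- target at the end, in percent of the substrate charged, midnight
- target at the end, in percent of the substrate charged, summer
- target at the end, in percent of the substrate charged, noon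
- target at the end, in percent of the substrate charged, spring
- target at the end, in percent of the substrate charged, dusk

The intermediate lives 0.00612 s without second nucleophile, far less than the 0.833 s of the substrate, so it does not pile up and each molecule chooses its path as it forms. The first nucleophile stands in excess and acts as a pseudo-first-order trap. With no second nucleophile present, target takes a share of 62.1%. The rule for these flasks is the crossover fraction, the fraction of its charge at which the second nucleophile takes as much intermediate as solvolysis and the first nucleophile together: 0.146. With the first nucleophile held at its charge and the second nucleophile at a fraction y of its own charge, the target share at that moment is the free share divided by one plus y over the crossover fraction.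

In the first instants of midnight, the second nucleophile stands near zero and the substrate is whole. Solvolysis and target formation then share the intermediate. At the substrate lifetime the midnight feed has brought 0.0556 of the charge of second nucleophile, if losses are ignored. In powers of ten that is −1.25 against −0.836 for the crossover, so the feed is still below it, and the share is 45.0%. This share at that one moment is the number I commit to for midnight. With losses still ignored, the midnight feed reaches the crossover at 2.19 s, when 7.22% of the substrate is left.

Dusk starts at the whole charge, above the crossover, with a share of 7.91%. In dusk, capture can consume 50.0% of the charge of second nucleophile, and at the remainder the share is 14.0%. With decay left aside, I expect dusk between those two shares, as an estimate and not a bound. In summer, decay by itself needs 14.8 s to bring the second nucleophile down to the crossover, close to the 15 s of the feed. Capture speeds that fall, and there my hand reckoning stops, with no figure for summer, noon or spring.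

The forecast names midnight, with 49% there, 29% in summer, 15% in noon, 24% in spring and 11% in dusk. Its ground, with "it" the second nucleophile, is that “target forms mainly when little of it is present”. For midnight it stands above my figure.

The flask gives 51.4% in midnight, 26.5% in summer, 26.4% in spring, 14.4% in noon and 11.0% in dusk. Other capture product ends at 15.5% in midnight against 82.2% in dusk. My midnight share lies 6.4 percentage points under the flask. A neighbour of midnight with first nucleophile at 0.88 M has a crossover fraction of 0.283 and a free share of 80.5%. At 0.0556 of the charge that gives 67.3%, and that flask ends with 71.4% of target.

The constants belong to no real substance, and the outcome is calculated.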